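**Retrosynthetic overview**
1. Target 17 ⇐ primary-selective acetylation of diol 16 ⇐ B-alkyl Suzuki coupling (13 + 14) ⇐ cis-selective reduction of ketone 12.
2. C1–C1' bond ⇐ Pd-catalysed dynamic kinetic asymmetric allylation of keto-butenolide 10 with racemic vinyloxirane 11 (sets C1', relays to C1).
3. Eight-membered ring ⇐ two-carbon ring expansion: alkyne 8 is inserted into the C(=O)–Cα bond of the bicyclic β-keto ester 7; acid then closes the butenolide.
4. 7 ⇐ (R)-3-methylcyclohexanone 1 by carbomethoxylation, dehydrogenation, dienol silylation and Simmons–Smith cyclopropanation anti to the methyl group.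
5. Ring order: cyclohexane (bought) → cyclopropane → cyclooctene (6 → 8) → butenolide.

Locants: C1–C8 are the eight ring carbons (C1 bears the side chain, C2=C3 is the butenolide alkene with C2 carrying the lactone CH2 and C3 the lactone C=O, C4/C5 are the cyclopropane CH carbons, C6 bears CH3, C7 is CH2, C8 bears O); C9 is the cyclopropane CH2; C1' is the side-chain methine. The target is (1R,4R,5R,6S,8S,1'S).
Assumption: the (S,S)-ligand is written in step 6 by analogy with known vinyl-epoxide reactions of this ligand family; if it gives the 1'R series, its enantiomer is used.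

Step 1
Reactants: 1 (R)-3-methylcyclohexanone
Product: 2 methyl (4R)-4-methyl-2-oxocyclohexane-1-carboxylate
Conditions: NaH (2.2 equiv), (MeO)2CO (3 equiv), THF, reflux; aq. HCl quench
Reagents that add atoms: dimethyl carbonate COC(=O)OC
Why: Claisen-type C-acylation under equilibrating conditions goes to the less hindered α-carbon (C6, away from the methyl group), and the existing stereocentre is not touched.

Step 2
Reactants: 2 methyl (4R)-4-methyl-2-oxocyclohexane-1-carboxylate
Product: 4 methyl (4R)-4-methyl-6-oxocyclohex-1-ene-1-carboxylate, via α-phenylselanyl keto ester 3 (not isolated)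
Conditions: PhSeCl (1.1 equiv), pyridine (1.2 equiv), CH2Cl2, 0 °C; then 30% H2O2, 0 °C to rt
Reagents that add atoms: none
Why: α-Selenenylation of the β-keto ester and syn-selenoxide elimination can only go toward the ring CH2, giving the 2-carbomethoxy enone without touching the methyl-bearing centre.

Step 3
Reactants: 4 methyl (4R)-4-methyl-6-oxocyclohex-1-ene-1-carboxylate
Product: 5 methyl (4S)-2-[(tert-butyldimethylsilyl)oxy]-4-methylcyclohexa-1,5-diene-1-carboxylate
Conditions: TBSOTf (1.2 equiv), Et3N (2 equiv), CH2Cl2, 0 °C to rt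
Reagents that add atoms: tert-butyldimethylsilyl triflate CC(C)(C)[Si](C)(C)OS(=O)(=O)C(F)(F)F
Why: Soft enolisation with γ-deprotonation gives the fully conjugated push–pull silyl dienol ether (thermodynamic isomer), which places the free alkene next to the methyl-bearing carbon and masks the β-keto ester; the stereocentre is unchanged (descriptor changes by priority only).

Step 4
Reactants: 5 methyl (4S)-2-[(tert-butyldimethylsilyl)oxy]-4-methylcyclohexa-1,5-diene-1-carboxylate
Product: 7 methyl (1R,5S,6R)-5-methyl-3-oxobicyclo[4.1.0]heptane-2-carboxylate, via cyclopropanated silyl enol ether 6 (not isolated)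
Conditions: Et2Zn (2.0 equiv), CH2I2 (2.0 equiv), CH2Cl2, 0 °C to rt; aq. NH4Cl; then 48% aq. HF, MeCN, 0 °C
Reagents that add atoms: diiodomethane ICI
Why: Furukawa–Simmons–Smith cyclopropanation takes the cis-disubstituted alkene (the tetrasubstituted, ester-bearing silyl enol ether alkene is hindered and deactivated) on the face anti to the adjacent methyl group, which sets C4 and C5 (4R,5R); HF then frees the β-keto ester.

Step 5
Reactants: 7 methyl (1R,5S,6R)-5-methyl-3-oxobicyclo[4.1.0]heptane-2-carboxylate; 8 trimethyl(prop-2-yn-1-yloxy)silane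
Product: 10 keto-butenolide (4R,5R,6S) of the cyclopropane-fused cyclooctenone, via ring-enlarged keto ester 9 (not isolated)
Conditions: 8 (1.5 equiv), [ReBr(CO)3(thf)]2 (2.5 mol %), BnNC (5 mol %), toluene, 50 °C; then TsOH·H2O (0.2 equiv), MeOH, rt
Reagents that add atoms: none
Why: Rhenium-catalysed formal insertion of a terminal alkyne into the C(=O)–Cα bond of a cyclic β-keto ester (the rhenium enolate adds Markovnikov to the alkyne, the alkenyl-metal adds to the ketone, and retro-aldol opening of the cyclobutene alkoxide enlarges the ring by two carbons) puts CH2OSiMe3 on C2 cis to the ester on C3, so acid closes the butenolide; no stereocentre is formed or touched.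

Step 6
Reactants: 10 keto-butenolide (4R,5R,6S); 11 2-vinyloxirane (racemic)
Product: 12 (1R,4R,5R,6S,1'S)-1-(1-hydroxybut-3-en-2-yl) keto-butenolide
Conditions: Pd2(dba)3·CHCl3 (2.5 mol %), (S,S)-DACH-naphthyl Trost ligand (7.5 mol %), 11 (1.2 equiv), CH2Cl2, rt; then DBU (10 mol %), rt
Reagents that add atoms: none
Why: Proposed new method: Pd(0)/L* opens racemic 11 to a zwitterionic π-allyl-Pd alkoxide whose diastereomers interconvert by π–σ–π; the alkoxide deprotonates the doubly activated C1–H2 of 10 (α to the ketone and vinylogous to the lactone) and the ion-paired dienolate attacks the internal allyl carbon on the ligand-defined face (sets C1', branched product, butenolide conjugation kept); C1 stays acidic and equilibrates through the ring-closed hemiketal, where the vinyl group prefers to sit trans to C2, which is the (1R,1'S) arrangement; the closest known reaction type is the Pd-catalysed dynamic kinetic asymmetric alkylation of vinyl epoxides with β-keto esters, not yet shown for a vinylogous keto-lactone pronucleophile giving a tertiary centre.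

Step 7
Reactants: 12 (1R,4R,5R,6S,1'S)-1-(1-hydroxybut-3-en-2-yl) keto-butenolide
Product: 13 (1R,4R,5R,6S,8S,1'S)-vinyl diol
Conditions: L-Selectride (2.2 equiv), THF, −78 °C; then H2O
Reagents that add atoms: none
Why: The bulky hydride attacks the C8 ketone (open form of the hemiketal) on the face anti to the branched C1 substituent, giving the alcohol cis to the side chain (8S); the lactone and the tetrasubstituted alkene are not reduced at −78 °C.

Step 8
Reactants: 13 (1R,4R,5R,6S,8S,1'S)-vinyl diol; 14 1-bromo-2-methylprop-1-ene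
Product: 16 (1R,4R,5R,6S,8S,1'S)-diol carrying the 4-methylpent-3-enyl chain, via tris(9-BBN) adduct 15 (not isolated)
Conditions: 9-BBN-H (3.4 equiv), THF, 0 °C to rt; then 14 (1.5 equiv), PdCl2(dppf) (5 mol %), AsPh3 (5 mol %), Cs2CO3 (3 equiv), DMF/H2O, rt to 50 °C
Reagents that add atoms: none
Why: Anti-Markovnikov hydroboration of the only reactive alkene (terminal vinyl; the butenolide alkene is tetrasubstituted and electron-poor) followed by B-alkyl Suzuki–Miyaura coupling builds the trisubstituted alkene terminus without touching any stereocentre.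

Step 9
Reactants: 16 (1R,4R,5R,6S,8S,1'S)-diol carrying the 4-methylpent-3-enyl chain
Product: 17 target (1R,4R,5R,6S,8S,1'S)-monoacetate CNP0267808.2
Conditions: Ac2O (1.1 equiv), 2,4,6-collidine, CH2Cl2, −20 °C
Reagents that add atoms: acetic anhydride CC(=O)OC(C)=O
Why: Kinetic acylation selects the unhindered primary hydroxyl over the hindered secondary C8 hydroxyl; no stereocentre is involved.

**Compound list**
1 | (R)-3-methylcyclohexanone | C[C@@H]1CCCC(=O)C1 | starting material
2 | methyl (4R)-4-methyl-2-oxocyclohexane-1-carboxylate (C1 epimers and enol) | COC(=O)C1CC[C@@H](C)CC1=O | intermediate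
3 | methyl (4R)-4-methyl-2-oxo-1-(phenylselanyl)cyclohexane-1-carboxylate (C1 epimers) | COC(=O)C1([Se]c2ccccc2)CC[C@@H](C)CC1=O | intermediate (not isolated)
4 | methyl (4R)-4-methyl-6-oxocyclohex-1-ene-1-carboxylate | COC(=O)C1=CC[C@@H](C)CC1=O | intermediate
5 | methyl (4S)-2-[(tert-butyldimethylsilyl)oxy]-4-methylcyclohexa-1,5-diene-1-carboxylate | COC(=O)C1=C(O[Si](C)(C)C(C)(C)C)C[C@H](C)C=C1 | intermediate
6 | methyl (1R,5S,6R)-3-[(tert-butyldimethylsilyl)oxy]-5-methylbicyclo[4.1.0]hept-2-ene-2-carboxylate | COC(=O)C=1[C@@H]2C[C@@H]2[C@@H](C)CC=1O[Si](C)(C)C(C)(C)C | intermediate (not isolated)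
7 | methyl (1R,5S,6R)-5-methyl-3-oxobicyclo[4.1.0]heptane-2-carboxylate (C2 epimers and enol) | COC(=O)C1[C@@H]2C[C@@H]2[C@@H](C)CC1=O | intermediate
8 | trimethyl(prop-2-yn-1-yloxy)silane | C#CCO[Si](C)(C)C | starting material
9 | methyl (1R,7S,8R,2Z)-7-methyl-5-oxo-3-{[(trimethylsilyl)oxy]methyl}bicyclo[6.1.0]non-2-ene-2-carboxylate | O=C1C/C(CO[Si](C)(C)C)=C(C(=O)OC)\[C@@H]2C[C@@H]2[C@@H](C)C1 | intermediate (not isolated)
10 | keto-butenolide (4R,5R,6S): C8 ketone, C1 methylene, C2=C3 in a fused 2(5H)-furanone, cis-cyclopropane on C4–C5 trans to the C6 methyl | O=C1CC2=C(C(=O)OC2)[C@@H]2C[C@@H]2[C@@H](C)C1 | intermediate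
11 | 2-vinyloxirane (racemic) | C=CC1CO1 | starting material
12 | (1R,4R,5R,6S,1'S)-1-(1-hydroxybut-3-en-2-yl) derivative of 10 (C8 ketone, in equilibrium with its ring-closed hemiketal form) | OC[C@@H](C=C)[C@@H]1C2=C(C(=O)OC2)[C@@H]2C[C@@H]2[C@@H](C)CC1=O | intermediate
13 | (1R,4R,5R,6S,8S,1'S)-vinyl diol: 12 with C8 reduced to the alcohol cis to the side chain | OC[C@@H](C=C)[C@@H]1C2=C(C(=O)OC2)[C@@H]2C[C@@H]2[C@@H](C)C[C@@H]1O | intermediate
14 | 1-bromo-2-methylprop-1-ene | CC(C)=CBr | starting material
15 | tris(9-BBN) adduct of 13: terminal alkyl-9-BBN, both hydroxyls as 9-BBN borinates | C1CCC2CCCC1B2OC[C@@H](CCB1C2CCCC1CCC2)[C@@H]1C2=C(C(=O)OC2)[C@@H]2C[C@@H]2[C@@H](C)C[C@@H]1OB1C2CCCC1CCC2 | intermediate (not isolated)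
16 | (1R,4R,5R,6S,8S,1'S)-diol with the complete 1-hydroxy-6-methylhept-5-en-2-yl side chain | OC[C@@H](CCC=C(C)C)[C@@H]1C2=C(C(=O)OC2)[C@@H]2C[C@@H]2[C@@H](C)C[C@@H]1O | intermediate
17 | CNP0267808.2, the primary acetate of 16 | CC(=O)OC[C@@H](CCC=C(C)C)[C@@H]1C2=C(C(=O)OC2)[C@@H]2C[C@@H]2[C@@H](C)C[C@@H]1O | target

**Totals**
Total step count: 9. Longest linear sequence: 9 steps (1 → 17).

**Steps most likely to fail**

Step 6 (the proposed new step). Risks are alkylation at the wrong site or twice, and weak control of C1. The fallback uses known chemistry, sets out from 10 and comes back at 16. 5-Methylhex-4-enal is condensed with nitromethane (cat. piperidine, 4 Å sieves, toluene, heat) through 6-methyl-1-nitrohept-5-en-2-ol F5 to (E)-6-methyl-1-nitrohepta-1,5-diene F6. Ketone 10 is added to it under a bifunctional tertiary-amine thiourea catalyst to give the nitro ketone Michael adduct F7, with C1' set by the catalyst and C1 equilibrated with DBU. L-Selectride then gives the nitro alcohol F8. A buffered Nef reaction (NaOMe, then TiCl3/NH4OAc) gives the hydroxy aldehyde F9, which sits as its five-membered lactol; the trans arrangement favoured there is the wanted one. NaBH4 reduces it to 16, so the Suzuki step is not needed on this path.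

Step 5. The α-carbon of 7 is flanked by the cyclopropane, so the rhenium enolate may add slowly to the alkyne. The fallback sets out from 7 and comes back at 10. Alkyne 8 is lithiated (n-BuLi, −78 °C) and acylated with Boc2O to tert-butyl 4-[(trimethylsilyl)oxy]but-2-ynoate F3. The sodium enolate of 7 (NaH, toluene) adds to it in a Michael sense, the alkenyl anion closes on the ketone and the cyclobutene alkoxide opens by retro-aldol to the ring-enlarged keto diester F4; this is the known base-mediated two-carbon enlargement of cyclic β-keto esters with acetylenic esters. TFA followed by warming removes the silyl and tert-butyl groups, decarboxylates the β-keto acid at C1 and closes the butenolide to 10.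

Step 4. The carbenoid may attack the silyl enol ether alkene instead, or show poor facial selectivity. The fallback changes the order of events, sets out from 4 and comes back at 10. Enone ester 4, reacting through its dienol tautomer, is taken directly into the rhenium-catalysed insertion with 8 to give the dienyl keto ester F1. TsOH in MeOH converts this to the dienone butenolide F2. The cis C4=C5 alkene of the eight-membered ring is then the only nucleophilic alkene and is cyclopropanated (Et2Zn, CH2I2, CF3CO2H, CH2Cl2) anti to the C6 methyl group to give 10.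

**Further compounds**
F1 | step 4 | methyl (7S,1Z,5Z)-7-methyl-5-oxo-3... dienyl keto ester: 9 with a cis C4=C5 alkene in place of the cyclopropane | O=C1C/C(CO[Si](C)(C)C)=C(C(=O)OC)\C=C/[C@@H](C)C1
F2 | step 4 | dienone butenolide: 10 with a cis C4=C5 alkene in place of the cyclopropane (6S) | O=C1CC2=C(C(=O)OC2)/C=C\[C@@H](C)C1
F3 | step 5 | tert-butyl 4-[(trimethylsilyl)oxy]but-2-ynoate | CC(C)(C)OC(=O)C#CCO[Si](C)(C)C
F4 | step 5 | ring-enlarged keto diester: 9 carrying a tert-butoxycarbonyl group on C1 (C1 epimers and enol) | O=C1C(C(=O)OC(C)(C)C)/C(CO[Si](C)(C)C)=C(C(=O)OC)\[C@@H]2C[C@@H]2[C@@H](C)C1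
F5 | step 6 | 6-methyl-1-nitrohept-5-en-2-ol (racemic) | CC(C)=CCCC(O)C[N+](=O)[O-]
F6 | step 6 | (E)-6-methyl-1-nitrohepta-1,5-diene | CC(C)=CCC/C=C/[N+](=O)[O-]
F7 | step 6 | (1R,4R,5R,6S,1'S)-nitro ketone: 10 carrying a 6-methyl-1-nitrohept-5-en-2-yl group on C1 | [O-][N+](=O)C[C@@H](CCC=C(C)C)[C@@H]1C2=C(C(=O)OC2)[C@@H]2C[C@@H]2[C@@H](C)CC1=O
F8 | step 6 | (1R,4R,5R,6S,8S,1'S)-nitro alcohol: F7 with C8 reduced to the alcohol cis to the side chain | [O-][N+](=O)C[C@@H](CCC=C(C)C)[C@@H]1C2=C(C(=O)OC2)[C@@H]2C[C@@H]2[C@@H](C)C[C@@H]1O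
F9 | step 6 | (1R,4R,5R,6S,8S,1'S)-hydroxy aldehyde (open form of the lactol): 16 with CHO in place of CH2OH | O=C[C@@H](CCC=C(C)C)[C@@H]1C2=C(C(=O)OC2)[C@@H]2C[C@@H]2[C@@H](C)C[C@@H]1O
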